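**Strategy.** Ring B (C1' ether carbon, C2' H, C3'–C5' Br, C6' hydroxyl carbon) is cut at C1'–C6' and C2'–C3'. The four neighbouring carbons C3'(Br), C4'(Br), C5'(Br) and C6'(OH) come from the carbon diene of symmetrical tetrabromothiophene 1,1-dioxide. C1'(OAr) and C2'(H) come from a terminal aryl ethynyl ether that carries ring A in its guaiacol-derived 2-methoxyphenyl form. One Diels–Alder/SO2-extrusion operation thus builds ring B with the diaryl ether in place and three bromines on their final carbons. The fourth bromine marks C6' for later exchange to hydroxyl. Ring A is brominated last, once its phenol is free.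

Key step: step 4

Remark: ring A is numbered C1 (OH), C2 and C4 (Br), C6 (ether oxygen). The terminal aryl ynol ether is assumed to survive a cold aqueous work-up and is used at once as a solution, without storage.

**Step 1**
Reactants: 1 2,3,4,5-tetrabromothiophene
Product: 3 2,3,4,5-tetrabromothiophene 1,1-dioxide, via tetrabromothiophene 1-oxide 2 (not isolated)
Conditions: H2O2·urea, (CF3CO)2O, CH2Cl2, 0 °C → rt
Reagents that add atoms: trifluoroperacetic acid, OOC(=O)C(F)(F)F, formed in the flask from hydrogen peroxide–urea, OO.NC(N)=O, and trifluoroacetic anhydride, O=C(OC(=O)C(F)(F)F)C(F)(F)F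
Why: Sulfur oxidation of a thiophene to its S,S-dioxide with a peracid: the electron-poor sulfur needs an oxidant as strong as CF3CO3H, and because S-oxide 2 is oxidized more readily than 1 the reaction should run through to the non-aromatic sulfone without touching the C–Br bonds.

**Step 2**
Reactants: 4 guaiacol (2-methoxyphenol); 5 trichloroethylene
Product: 7 (E)-1-[(1,2-dichloroethenyl)oxy]-2-methoxybenzene, via dichloroacetylene 6 (not isolated)
Conditions: K2CO3, DMF, 70 °C
Reagents that add atoms: none
Why: Base-mediated O-vinylation of a phenol with trichloroethylene (elimination–addition): K2CO3 dehydrochlorinates 5 to dichloroacetylene 6 in solution, and anti addition of the phenoxide of 4 across the triple bond followed by protonation should give the (E)-1,2-dichlorovinyl ether, the methyl ether being inert.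

**Step 3**
Reactants: 7 (E)-1-[(1,2-dichloroethenyl)oxy]-2-methoxybenzene
Product: 10 1-(ethynyloxy)-2-methoxybenzene, via chloroethynyl ether 8 (not isolated), via lithium acetylide 9 (not isolated)
Conditions: n-BuLi (2.3 equiv), THF, −78 → −40 °C; H2O, −78 °C
Reagents that add atoms: none
Why: Dichlorovinyl ether to ynol ether conversion with two equivalents of n-BuLi: deprotonation and β-elimination of LiCl give chloroalkyne 8, chlorine–lithium exchange gives acetylide 9, and cold protonation should release the terminal ynol ether, which as an aryl ether has no O-alkyl β-hydrogen and so cannot fragment by the retro-ene path.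

**Step 4**
Reactants: 3 2,3,4,5-tetrabromothiophene 1,1-dioxide; 10 1-(ethynyloxy)-2-methoxybenzene
Product: 12 1,2,3,4-tetrabromo-5-(2-methoxyphenoxy)benzene, via bridged sulfone cycloadduct 11 (not isolated)
Conditions: 10 (1.2 equiv, slow addition), PhMe, 0 → 60 °C, −SO2
Reagents that add atoms: none
Why: Proposed new method: the LUMO-lowered, non-aromatic sulfone diene 3 and the electron-rich ynol ether 10 should react in an inverse-electron-demand Diels–Alder addition in which the nucleophilic CH terminus of 10 bonds to one C–Br terminus of the diene (C2'–C3') and the oxygen-bearing carbon to the other (C1'–C6'), giving 7-thianorbornadiene dioxide 11, which then loses SO2 in a thermally allowed cheletropic step driven by aromatization. The closest known reaction type is the cycloaddition of tetrahalothiophene 1,1-dioxides with alkenes and unactivated alkynes followed by SO2 extrusion, together with the inverse-demand cycloaddition–extrusion of electron-rich alkynes (ynol ethers, ynamines) with electron-poor 2-pyrones and 1,2,4,5-tetrazines; what is new is the pairing of an ynol ether with this diene class. Ring B is closed by intermolecular [4+2] annulation, both ring bonds being made in the cycloaddition and the aromatic sextet completed by loss of the one-atom sulfonyl bridge. No stereocentre is set, because the two bridgehead centres of racemic 11 disappear on aromatization. No regiochemistry arises since 3 is symmetrical, so either orientation gives 12; the selectivity needed is concerted [4+2] addition over stepwise [2+2] addition or oligomerization of 10, which the s-cis-locked diene, the non-polar solvent and slow addition of 10 to 3 at low temperature should secure.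

**Step 5**
Reactants: 12 1,2,3,4-tetrabromo-5-(2-methoxyphenoxy)benzene
Product: 15 2,3,4-tribromo-6-(2-methoxyphenoxy)phenol, via arylmagnesium chloride 13 (not isolated), via dimethyl arylboronate 14 (not isolated)
Conditions: iPrMgCl·LiCl (1.05 equiv), PhMe/THF, −40 °C; B(OMe)3, −40 → 0 °C; 30% H2O2, AcOH, 0 °C → rt
Reagents that add atoms: hydrogen peroxide, OO
Why: Ether-directed bromine–magnesium exchange on a polybromoarene, then borylation and peroxide oxidation (arylboronate to phenol): C6'–Br is the only bromine next to the aryloxy oxygen, which together with the ring A methoxy oxygen offers a two-point binding site that holds the magnesium reagent beside this bromine and inductively stabilizes the carbanion, so 13 should form at C6', be trapped as 14 and be oxidized with the oxygen placed on the same carbon; at −40 °C the ortho-bromo Grignard reagent should not collapse to an aryne.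

**Step 6**
Reactants: 15 2,3,4-tribromo-6-(2-methoxyphenoxy)phenol
Product: 16 2,3,4-tribromo-6-(2-hydroxyphenoxy)phenol
Conditions: BBr3 (3 equiv), CH2Cl2, −78 °C → rt; H2O
Reagents that add atoms: none
Why: Lewis-acid demethylation of an aryl methyl ether: BBr3 binds the methoxy oxygen and bromide attacks the methyl group in an SN2 step, while the diaryl ether, which has no sp3 carbon on oxygen, and the aryl bromides should be untouched.

**Step 7**
Reactants: 16 2,3,4-tribromo-6-(2-hydroxyphenoxy)phenol
Product: 17 2,3,4-tribromo-6-(3,5-dibromo-2-hydroxyphenoxy)phenol (target)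
Conditions: Br2 (2.05 equiv), AcOH/CH2Cl2, 0 °C → rt
Reagents that add atoms: bromine, BrBr
Why: Electrophilic aromatic bromination directed by a phenol: the ring A hydroxyl is the strongest donor and directs to its free ortho (C2) and para (C4) carbons, while ring B offers only C2'–H, meta to its hydroxyl on a ring deactivated by three bromines, so two equivalents of Br2 should stop at the target.

**Compound list**
1 | 2,3,4,5-tetrabromothiophene | Brc1sc(Br)c(Br)c1Br | starting material
2 | 2,3,4,5-tetrabromothiophene 1-oxide | O=S1C(Br)=C(Br)C(Br)=C1Br | intermediate (not isolated)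
3 | 2,3,4,5-tetrabromothiophene 1,1-dioxide | O=S1(=O)C(Br)=C(Br)C(Br)=C1Br | intermediate
4 | guaiacol (2-methoxyphenol) | COc1ccccc1O | starting material
5 | trichloroethylene | ClC=C(Cl)Cl | starting material
6 | dichloroacetylene | ClC#CCl | intermediate (not isolated)
7 | (E)-1-[(1,2-dichloroethenyl)oxy]-2-methoxybenzene | COc1ccccc1O/C(Cl)=C\Cl | intermediate
8 | 1-[(chloroethynyl)oxy]-2-methoxybenzene | COc1ccccc1OC#CCl | intermediate (not isolated)
9 | lithium (2-methoxyphenoxy)acetylide | COc1ccccc1OC#C[Li] | intermediate (not isolated)
10 | 1-(ethynyloxy)-2-methoxybenzene | COc1ccccc1OC#C | intermediate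
11 | 1,4,5,6-tetrabromo-2-(2-methoxyphenoxy)-7-thiabicyclo[2.2.1]hepta-2,5-diene 7,7-dioxide (racemic, one enantiomer drawn) | COc1ccccc1OC1=C[C@@]2(Br)C(Br)=C(Br)[C@]1(Br)S2(=O)=O | intermediate (not isolated)
12 | 1,2,3,4-tetrabromo-5-(2-methoxyphenoxy)benzene | COc1ccccc1Oc1cc(Br)c(Br)c(Br)c1Br | intermediate
13 | [2,3,4-tribromo-6-(2-methoxyphenoxy)phenyl]magnesium chloride | COc1ccccc1Oc1cc(Br)c(Br)c(Br)c1[Mg]Cl | intermediate (not isolated)
14 | dimethyl [2,3,4-tribromo-6-(2-methoxyphenoxy)phenyl]boronate | COc1ccccc1Oc1cc(Br)c(Br)c(Br)c1B(OC)OC | intermediate (not isolated)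
15 | 2,3,4-tribromo-6-(2-methoxyphenoxy)phenol | COc1ccccc1Oc1cc(Br)c(Br)c(Br)c1O | intermediate
16 | 2,3,4-tribromo-6-(2-hydroxyphenoxy)phenol | Oc1ccccc1Oc1cc(Br)c(Br)c(Br)c1O | intermediate
17 | 2,3,4-tribromo-6-(3,5-dibromo-2-hydroxyphenoxy)phenol | Oc1c(Br)cc(Br)cc1Oc1cc(Br)c(Br)c(Br)c1O | target

**Step count.** Total: 7 steps. Longest linear sequence: 6 steps (steps 2 to 7, from guaiacol 4).

**Steps most likely to fail**

1. Step 4 (bears the label). The ynol ether may be consumed by stepwise polar addition to the sulfone, giving [2+2] adducts or oligomers, faster than the concerted cycloaddition. The fallback uses known chemistry and sets out from guaiacol 4. Commercial 1,2,3-tribromo-5-fluorobenzene (Fc1cc(Br)c(Br)c(Br)c1) is lithiated between fluorine and bromine with LiN(iPr)2 (THF, −78 °C) and formylated with DMF to give 2,3,4-tribromo-6-fluorobenzaldehyde F1. SNAr of 4 on the aldehyde-activated fluoride (K2CO3, DMF, 60 °C) gives 2,3,4-tribromo-6-(2-methoxyphenoxy)benzaldehyde F2. Baeyer–Villiger (Dakin-type) oxidation with mCPBA gives 2,3,4-tribromo-6-(2-methoxyphenoxy)phenyl formate F3, and methanolysis (K2CO3, MeOH) gives phenol 15, where the route is rejoined for steps 6 and 7.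

2. Step 5. The exchange may take place at an inner bromine (C5' or C4', each flanked by two bromines) or at C3' in competition with C6', so that the hydroxyl ends up on the wrong carbon. The fallback sets out from 12 and replaces the neutral ether chelation by an anionic tether. BBr3 first removes the methyl group to give 2-(2,3,4,5-tetrabromophenoxy)phenol F4. MeMgCl (1 equiv) converts it into chloromagnesium 2-(2,3,4,5-tetrabromophenoxy)phenoxide F5. The covalently bound magnesium phenoxide should then hold iPrMgCl·LiCl next to the nearest bromine, C6'–Br, and give the doubly magnesiated species F6. B(OMe)3 and then H2O2/AcOH should lead directly to bisphenol 16, where the route is rejoined before step 7.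

3. Step 3. The terminal ynol ether may oligomerize or hydrate during work-up and concentration before it meets the diene. The fallback sets out from acetylide 9 in the flask of step 3. Quenching with Me3SiCl in place of water gives trimethyl[(2-methoxyphenoxy)ethynyl]silane F7, which should tolerate chromatography and storage. Cycloaddition with 3 (PhMe, 80–110 °C) through the silylated bridged sulfone F8 and loss of sulfur dioxide should give trimethyl[2,3,4,5-tetrabromo-6-(2-methoxyphenoxy)phenyl]silane F9. Fluoride-induced protodesilylation (Bu4NF, wet THF) of this aryl silane, flanked by oxygen and bromine, returns 12.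

**Further compounds**
F1 | step 4 | 2,3,4-tribromo-6-fluorobenzaldehyde | O=Cc1c(F)cc(Br)c(Br)c1Br
F2 | step 4 | 2,3,4-tribromo-6-(2-methoxyphenoxy)benzaldehyde | COc1ccccc1Oc1cc(Br)c(Br)c(Br)c1C=O
F3 | step 4 | 2,3,4-tribromo-6-(2-methoxyphenoxy)phenyl formate | COc1ccccc1Oc1cc(Br)c(Br)c(Br)c1OC=O
F4 | step 5 | 2-(2,3,4,5-tetrabromophenoxy)phenol | Oc1ccccc1Oc1cc(Br)c(Br)c(Br)c1Br
F5 | step 5 | chloromagnesium 2-(2,3,4,5-tetrabromophenoxy)phenoxide | Cl[Mg]Oc1ccccc1Oc1cc(Br)c(Br)c(Br)c1Br
F6 | step 5 | chloromagnesium 2-[2,3,4-tribromo-6-(chloromagnesio)phenoxy]phenoxide | Cl[Mg]Oc1ccccc1Oc1cc(Br)c(Br)c(Br)c1[Mg]Cl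
F7 | step 3 | trimethyl[(2-methoxyphenoxy)ethynyl]silane | COc1ccccc1OC#C[Si](C)(C)C
F8 | step 3 | 1,4,5,6-tetrabromo-2-(2-methoxyphenoxy)-3-(trimethylsilyl)-7-thiabicyclo[2.2.1]hepta-2,5-diene 7,7-dioxide (racemic, one enantiomer drawn) | COc1ccccc1OC1=C([Si](C)(C)C)[C@@]2(Br)C(Br)=C(Br)[C@]1(Br)S2(=O)=O
F9 | step 3 | trimethyl[2,3,4,5-tetrabromo-6-(2-methoxyphenoxy)phenyl]silane | COc1ccccc1Oc1c([Si](C)(C)C)c(Br)c(Br)c(Br)c1Br
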